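Freeze the sum of target and isomer of the product once it is made, and follow how that sum splits.

    target ⇌ isomer of the product (K1 = 7.6, k1 = 0.018 /h)
    2 chain carrier → ended chains B (k2 = 1 × 10⁹ /M/s)
    coupling partner + chain carrier ⇌ target + initiating radical (K3 = 0.25, k3 = 24000 /M/s)
    2 initiating radical → ended chains A (k4 = 1.3 × 10⁹ /M/s)
    substrate + initiating radical → chain carrier (k5 = 59000 /M/s)
    initiator → 2 initiating radical (k6 = 0.17 /h)

| setting | spring | dusk | winter | noon |
|---|---|---|---|---|
| substrate | 20 mM | 20 mM | 20 mM | 20 mM (fed, over 20.0 h) |
| coupling partner | 50.0 mM | 50.0 mM | 50.0 mM (fed, over 20.0 h) | 50.0 mM |
| initiator | 0.20 mM | 0.20 mM | 0.20 mM | 0.20 mM |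
| remark | one stirred flow tank at steady state, fed with the mixture as stated, mean residence time 20 h | everything together in a closed stirred flask, run for 20 h | a stirred flask in which coupling partner is dosed at a steady rate over 20.0 h without added volume, worked up at 20 h | all but substrate at the start; substrate goes in evenly over 20.0 h, the run ends at 20 h |
| time |  | 20 h | 20 h | 20 h |

* the set-up with the highest amount of target at the outlet or at the end, in percent of the substrate put in ("none" if the first two lie within 2 percentage points) (spring / dusk / winter / noon / none)
* amount of target at the outlet or at the end, in percent of the substrate put in, spring
* amount of target at the outlet or at the end, in percent of the substrate put in, dusk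
* amount of target at the outlet or at the end, in percent of the substrate put in, winter
* amount of target at the outlet or at the end, in percent of the substrate put in, noon

- percentages count the substrate that a species holds: one ended chains B counts as two
- for a step with 2 of a species take k times the square, and two of it per event
- the stated concentrations are those of everything mixed, before any reaction; amounts are the same in each set-up
- the feed brings no volume worth counting
- run time (dusk): 20 h

- Write k = 0.018 /h and K = 7.6 for the rate and equilibrium constants of target ⇌ isomer of the product. The split then relaxes with the return time τ = 1/(k + k/K) = 49.1 h, the relaxation time of a reversible first-order step. It is longer than the run of 20 h.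
- Of target made a hours earlier, the share still target is F(a) = f + (1 − f)·exp(−a/τ), where f = 1/(1 + K) = 11.6% is the equilibrium share.
- First estimate, for dusk: with the whole sum made at the start, F at 20 h is 70.4%.
- Objection: the sum may leak, since step 3 runs backward and hands target to chain carrier. But that chain carrier can return as target, and a loss needs a chain end. The charged initiator can supply 0.400 mM of radicals, and each chain end takes two of them. So ended chains B hold 2.00% of the substrate at most, and the sum, once made, is treated as frozen.
- Second objection: target is not all made at the start. The initiator lives 5.88 h, less than the run, so in dusk an age of the run less that lifetime is a fair alternative. That gives F = 77.9%. This reckoning therefore puts dusk between 70.4% and 77.9% of whatever has been made, with conversion left unreckoned.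
- For winter and noon, target formed evenly would have a mean age of 10.0 h, which gives F = 83.7%, larger than in dusk. But the initiator's lifetime is shorter than the dosing time, so late doses may convert less, and this reckoning does not say how much.
- The forecast names dusk as best, with 56% for spring, 72% for dusk, 61% for winter and 47% for noon. Its ground is that the batch flask “uses the radical flux while the initiator is fresh”.
- The simulation gives dusk as best, as forecast, at 69.7%, with spring at 55.8%, winter at 57.9% and noon at 51.8%. In dusk, half of the turnover of step 3 up to the asked time is done by 1.80 h. Taking the run less that time as the age, with 5.19% of the substrate left, F times the substrate used gives 68.9%. For dusk the result means a clock: its target is made early and then ages towards isomer of the product, which holds 23.8% at the end.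
- Second flask, dusk read at 3.0 d: the same age rule, with 2.6% of the substrate left, gives 31.9%. The computed result is 32.6%.

Its constants were set for the occasion; what happens was integrated by code.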